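The ten-membered carbocycle (ring A, C1–C10) is closed last at the C3–C4 single bond. The step exploits the 1,5-diene array C1=C10/C4=C5: C3 is homoallylic to C1=C10, so it can be unveiled from a terminal C1=C10–C2=C3 diene by hydroboration, and C4 is the olefinic carbon of the ring-cis C4=C5 bond, preset as a (Z)-alkenyl iodide. One operation, a B-alkyl Suzuki–Miyaura macrocyclisation, forms the ring with both olefin geometries intact. Its precursor is an open-chain trans-α-methylene-γ-butyrolactone (ring B, C6/C7) carrying both arms, built by anti-selective allylboration of a (Z)-β-iodoenal with a geometry-defined 2-(methoxycarbonyl)allylboronate.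

Key step: step 14

Remark: germacrane numbering of 31 is used for every compound (ring carbons C1–C10, C14 on C10, C15 on C4, lactone C6–O–C12(=O)–C11(=C13H2)–C7, acyloxy group on C8); ICH2Bpin and all starting materials are taken to be commercial.

Step 1
Reactants: 1 methyl 4-chloro-4-oxobutanoate; 2 bis(trimethylsilyl)acetylene
Product: 3 methyl 4-oxo-6-(trimethylsilyl)hex-5-ynoate
Conditions: AlCl3, CH2Cl2, 0 °C
Reagents that add atoms: none
Why: Friedel–Crafts-type acylation of the silylalkyne (ipso substitution of one C–Si bond by the acid chloride) should give the silyl ynone, the methyl ester being inert.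

Step 2
Reactants: 3 methyl 4-oxo-6-(trimethylsilyl)hex-5-ynoate
Product: 5 (R)-5-[(trimethylsilyl)ethynyl]dihydrofuran-2(3H)-one, via methyl (R)-4-hydroxy-6-(trimethylsilyl)hex-5-ynoate 4 (not isolated)
Conditions: RuCl[(R,R)-TsDPEN](p-cymene) (1 mol %), iPrOH, rt; then TsOH·H2O (cat.), CH2Cl2, rt
Reagents that add atoms: none
Why: Noyori asymmetric transfer hydrogenation of the alkynyl ketone should set C8 as (R) under catalyst control (the alkynyl group takes the place of the aryl group in the usual model, hence the (R,R)-ligand), and the γ-hydroxy ester then lactonises under acid.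

Step 3
Reactants: 5 (R)-5-[(trimethylsilyl)ethynyl]dihydrofuran-2(3H)-one; 6 acrolein
Product: 7 (5R)-3-(1-hydroxyprop-2-en-1-yl)-5-[(trimethylsilyl)ethynyl]dihydrofuran-2(3H)-one (diastereomer mixture at C10 and C1)
Conditions: LiN(iPr)2, THF, −78 °C; then acrolein, −78 °C; AcOH
Reagents that add atoms: none
Why: Aldol addition of the lactone lithium enolate to acrolein (1,2-addition at low temperature) attaches C1–C3, and the two new stereocentres do not matter because step 4 removes them.

Step 4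
Reactants: 7 aldol adduct
Product: 9 (3E,5R)-3-(prop-2-en-1-ylidene)-5-[(trimethylsilyl)ethynyl]dihydrofuran-2(3H)-one, via methanesulfonate of the aldol adduct 8 (not isolated)
Conditions: MsCl, Et3N, CH2Cl2, 0 °C; then DBU, rt
Reagents that add atoms: none
Why: Mesylation and E1cB elimination (aldol condensation) should give mainly the thermodynamically favoured (E)-alkylidene lactone, in which C2 is cis to C9 as the ring-cis C1=C10 olefin requires.

Step 5
Reactants: 9 (E)-dienyl lactone
Product: 10 (2E,4R)-2-(prop-2-en-1-ylidene)-6-(trimethylsilyl)hex-5-yne-1,4-diol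
Conditions: iBu2AlH (4 equiv), CH2Cl2, −78 → 0 °C; aq. KNaC4H4O6 work-up
Reagents that add atoms: none
Why: Hydride reduction of the lactone (1,2-reduction of the dienoate) frees the C14 and C8 hydroxyls and leaves the diene and the silylalkyne untouched.

Step 6
Reactants: 10 dienyl diol
Product: 12 (3E,6R)-4-{[(tert-butyldimethylsilyl)oxy]methyl}-6-[(triethylsilyl)oxy]-8-(trimethylsilyl)octa-1,3-dien-7-yne, via C14 mono-TBS ether 11 (not isolated)
Conditions: TBSCl (1.05 equiv), imidazole, DMF, −20 → 0 °C; then Et3SiCl (1.3 equiv), rt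
Reagents that add atoms: tert-butyldimethylsilyl chloride (CC(C)(C)[Si](C)(C)Cl); chlorotriethylsilane (CC[Si](CC)(CC)Cl)
Why: Silyl ether formation is much faster at the primary allylic C14 hydroxyl than at the secondary propargylic C8 hydroxyl, so sequential silylation should place TBS on O14 and the more acid-labile TES on O8.

Step 7
Reactants: 12 bis-silyl ether
Product: 14 methyl (4R,6E)-6-{[(tert-butyldimethylsilyl)oxy]methyl}-4-[(triethylsilyl)oxy]nona-6,8-dien-2-ynoate, via lithium acetylide 13 (not isolated)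
Conditions: MeLi·LiBr, THF, 0 °C → rt; then ClCO2Me, −78 → 0 °C
Reagents that add atoms: methyl chloroformate (COC(=O)Cl)
Why: Cleavage of the alkynyl C–Si bond by methyllithium gives the lithium acetylide, whose C-acylation by the chloroformate installs C12.

Step 8
Reactants: 14 ynoate
Product: 16 methyl (2Z,4R,6E)-6-{[(tert-butyldimethylsilyl)oxy]methyl}-2-[(4,4,5,5-tetramethyl-1,3,2-dioxaborolan-2-yl)methyl]-4-[(triethylsilyl)oxy]nona-2,6,8-trienoate, via α-(diisobutylalumanyl) enoate 15 (not isolated)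
Conditions: iBu2AlH, HMPA, THF, 0 °C; then ICH2Bpin, 0 °C → rt
Reagents that add atoms: 2-(iodomethyl)-4,4,5,5-tetramethyl-1,3,2-dioxaborolane (ICB1OC(C)(C)C(C)(C)O1)
Why: Conjugate syn-hydroalumination of the ynoate (hydride to C7, aluminium to C11) and C-alkylation of the alkenylalane with retention, the known route from alkynoates to 2-alkoxycarbonyl allylboronates, should leave C8 cis to the ester and trans to CH2B, the (E)-crotyl-type geometry that an anti allylboration needs.

Step 9
Reactants: 17 but-2-yne-1,4-diol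
Product: 18 4-[(4-methoxybenzyl)oxy]but-2-yn-1-ol
Conditions: NaH (1 equiv), 4-methoxybenzyl chloride, THF/DMF, 0 °C → rt (diol in threefold excess)
Reagents that add atoms: 4-methoxybenzyl chloride (COc1ccc(CCl)cc1)
Why: Williamson etherification of the mono-alkoxide, with the diol in excess, should give the mono-PMB ether.

Step 10
Reactants: 18 mono-PMB ether
Product: 20 (Z)-3-iodo-4-[(4-methoxybenzyl)oxy]but-2-en-1-ol, via cyclic sodium alkenylalkoxyaluminate 19 (not isolated)
Conditions: NaAlH2(OCH2CH2OCH3)2, THF, 0 °C; then I2, −78 → 0 °C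
Reagents that add atoms: iodine (II)
Why: Hydroxyl-directed trans-hydroalumination of the propargylic alcohol (hydride to C5, aluminium to C4 within a five-membered alkoxyaluminate) and iodinolysis with retention should place iodine on C4 cis to C6.

Step 11
Reactants: 20 (Z)-iodo allylic alcohol
Product: 21 (Z)-3-iodo-4-[(4-methoxybenzyl)oxy]but-2-enal
Conditions: MnO2, CH2Cl2, rt, dark; used at once
Reagents that add atoms: none
Why: MnO2 oxidation of the allylic alcohol should give the β-iodoenal without loss of the (Z) geometry.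

Step 12
Reactants: 16 allylboronate; 21 (Z)-β-iodoenal
Product: 24 hydroxy trans-lactone (α-methylene-γ-butyrolactone; C6 bears (Z)-CH=C(I)CH2OPMB; C7 bears CH(OH)CH2C(CH2OTBS)=CH–CH=CH2; H6/H7 trans; C6 C7 C8 arranged as in 31), via O-boryl allylboration adduct 22 (not isolated), via C8-O-TES trans-lactone 23 (not isolated)
Conditions: Sc(OTf)3 (10 mol %), CH2Cl2, −40 → 0 °C; TsOH·H2O (cat.), rt; then PPTS, MeOH, 0 °C → rt
Reagents that add atoms: none
Why: Lewis-acid-catalysed allylboration through a closed chair (Zimmerman–Traxler-type) transition state with C8 and the aldehyde substituent equatorial should give the anti adduct and hence the trans-lactone at C6/C7; the face of C7 is set by C8 through A1,3 strain with the cis ester (H8 in the olefin plane, attack anti to the C8–C9 bond, silyloxy group outside), and acidic methanol then removes only the secondary TES ether.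

Step 13
Reactants: 24 hydroxy trans-lactone; 25 (S)-2-methylbutanoic anhydride
Product: 26 (S)-2-methylbutanoate of 24 at O8
Conditions: DMAP (cat.), Et3N, CH2Cl2, 0 °C → rt
Reagents that add atoms: none
Why: DMAP-catalysed acyl transfer (Steglich-type acylation) to the only free hydroxyl should proceed with retention at C8 and at the acyl stereocentre.

Step 14
Reactants: 26 seco ester (iodide on C4, terminal diene C1=C10–C2=C3)
Product: 28 macrocycle (14-O-TBS 15-O-PMB ether of the germacranolide ester), via B-alkyl-9-BBN 27 (not isolated)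
Conditions: 9-BBN (1.1 equiv), THF, 0 °C → rt; then syringe-pump addition to PdCl2(dppf) (20 mol %), AsPh3, Cs2CO3, DMF/THF/H2O, rt → 40 °C, final 1 mM
Reagents that add atoms: none
Why: 9-BBN adds anti-Markovnikov to the only monosubstituted olefin, the C2=C3 terminus of the C1=C10–C2=C3 diene, to give the homoallylic borane 27; zerovalent palladium then inserts into the C4–I bond, base-assisted transmetalation transfers the C3 alkyl group and reductive elimination forms the C3–C4 bond. The closest known reaction type is the B-alkyl Suzuki–Miyaura macrocyclisation run directly after hydroboration of a diene terminus. Ring A, the ten-membered carbocycle, closes by C(sp3)–C(sp2) reductive elimination from an eleven-membered alkyl(alkenyl)palladium ring and ends trans-fused to the existing lactone ring B; no other ring forms. No stereocentre is created: the ring-cis C4=C5 geometry is carried over from the (Z)-iodide with retention and the C1=C10 geometry from the (E)-alkylidene unit, while C6, C7 and C8 are untouched. The step needs chemoselective hydroboration of the vinyl terminus over the exocyclic C11=C13 methylene and the trisubstituted olefins, and ring closure over oligomerisation. The conjugated 1,1-disubstituted methylene lactone is electronically deactivated towards the electrophilic borane, a near-stoichiometric charge of 9-BBN at 0 °C and slow addition at high dilution secure the rest, and the trans-lactone with two cis-oriented olefinic arms turns C3 and C4 towards each other.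

Step 15
Reactants: 28 macrocycle
Product: 29 C14 allylic alcohol (15-O-PMB ether)
Conditions: HF·pyridine, pyridine, THF, 0 °C → rt
Reagents that add atoms: none
Why: Fluoride-mediated desilylation should cleave the primary TBS ether while the PMB ether, the ester and the lactone stay intact.

Step 16
Reactants: 29 C14 allylic alcohol
Product: 30 C14 enal (15-O-PMB ether of 31)
Conditions: MnO2, CH2Cl2, rt
Reagents that add atoms: none
Why: MnO2 oxidation of the only free (allylic) hydroxyl should give the (E)-enal with C2 trans to the formyl group and without olefin migration.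

Step 17
Reactants: 30 C14 enal PMB ether
Product: 31 target CNP0168859.6
Conditions: DDQ, CH2Cl2/pH 7 phosphate buffer, 0 °C
Reagents that add atoms: none
Why: Oxidative PMB cleavage by DDQ (benzylic hydride abstraction, hydrolysis of the oxocarbenium ion) should free the C15 hydroxyl under buffered conditions that spare the enal, the esters and the olefins.

Compound list
1 | methyl 4-chloro-4-oxobutanoate | COC(=O)CCC(Cl)=O | starting material
2 | bis(trimethylsilyl)acetylene | C[Si](C)(C)C#C[Si](C)(C)C | starting material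
3 | methyl 4-oxo-6-(trimethylsilyl)hex-5-ynoate | COC(=O)CCC(=O)C#C[Si](C)(C)C | intermediate
4 | methyl (R)-4-hydroxy-6-(trimethylsilyl)hex-5-ynoate | COC(=O)CC[C@@H](O)C#C[Si](C)(C)C | intermediate (not isolated)
5 | (R)-5-[(trimethylsilyl)ethynyl]dihydrofuran-2(3H)-one | O=C1CC[C@@H](O1)C#C[Si](C)(C)C | intermediate
6 | acrolein | C=CC=O | starting material
7 | (5R)-3-(1-hydroxyprop-2-en-1-yl)-5-[(trimethylsilyl)ethynyl]dihydrofuran-2(3H)-one, diastereomer mixture | O=C1C(C(O)C=C)C[C@@H](O1)C#C[Si](C)(C)C | intermediate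
8 | methanesulfonate of 7 | O=C1C(C(OS(C)(=O)=O)C=C)C[C@@H](O1)C#C[Si](C)(C)C | intermediate (not isolated)
9 | (3E,5R)-3-(prop-2-en-1-ylidene)-5-[(trimethylsilyl)ethynyl]dihydrofuran-2(3H)-one | O=C1/C(=C/C=C)C[C@@H](O1)C#C[Si](C)(C)C | intermediate
10 | (2E,4R)-2-(prop-2-en-1-ylidene)-6-(trimethylsilyl)hex-5-yne-1,4-diol | C=C/C=C(/CO)C[C@@H](O)C#C[Si](C)(C)C | intermediate
11 | (3E,6R)-4-{[(tert-butyldimethylsilyl)oxy]methyl}-8-(trimethylsilyl)octa-1,3-dien-7-yn-6-ol | C=C/C=C(/CO[Si](C)(C)C(C)(C)C)C[C@@H](O)C#C[Si](C)(C)C | intermediate (not isolated)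
12 | (3E,6R)-4-{[(tert-butyldimethylsilyl)oxy]methyl}-6-[(triethylsilyl)oxy]-8-(trimethylsilyl)octa-1,3-dien-7-yne | C=C/C=C(/CO[Si](C)(C)C(C)(C)C)C[C@@H](O[Si](CC)(CC)CC)C#C[Si](C)(C)C | intermediate
13 | lithium acetylide from 12 (lithium in place of the trimethylsilyl group) | C=C/C=C(/CO[Si](C)(C)C(C)(C)C)C[C@@H](O[Si](CC)(CC)CC)C#C[Li] | intermediate (not isolated)
14 | methyl (4R,6E)-6-{[(tert-butyldimethylsilyl)oxy]methyl}-4-[(triethylsilyl)oxy]nona-6,8-dien-2-ynoate | C=C/C=C(/CO[Si](C)(C)C(C)(C)C)C[C@@H](O[Si](CC)(CC)CC)C#CC(=O)OC | intermediate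
15 | α-(diisobutylalumanyl) enoate from 14 (aluminium on C11 trans to C8, C8 cis to the ester) | C=C/C=C(/CO[Si](C)(C)C(C)(C)C)C[C@@H](O[Si](CC)(CC)CC)/C=C(/[Al](CC(C)C)CC(C)C)C(=O)OC | intermediate (not isolated)
16 | methyl (2Z,4R,6E)-6-{[(tert-butyldimethylsilyl)oxy]methyl}-2-[(4,4,5,5-tetramethyl-1,3,2-dioxaborolan-2-yl)methyl]-4-[(triethylsilyl)oxy]nona-2,6,8-trienoate | C=C/C=C(/CO[Si](C)(C)C(C)(C)C)C[C@@H](O[Si](CC)(CC)CC)/C=C(/CB1OC(C)(C)C(C)(C)O1)C(=O)OC | intermediate
17 | but-2-yne-1,4-diol | OCC#CCO | starting material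
18 | 4-[(4-methoxybenzyl)oxy]but-2-yn-1-ol | OCC#CCOCc1ccc(OC)cc1 | intermediate
19 | cyclic sodium alkenylalkoxyaluminate (aluminium on C4 and on O6, two 2-methoxyethoxy ligands) | [Na+].COCCO[Al-]1(OCCOC)OCC=C1COCc1ccc(OC)cc1 | intermediate (not isolated)
20 | (Z)-3-iodo-4-[(4-methoxybenzyl)oxy]but-2-en-1-ol | OC/C=C(\I)COCc1ccc(OC)cc1 | intermediate
21 | (Z)-3-iodo-4-[(4-methoxybenzyl)oxy]but-2-enal | O=C/C=C(\I)COCc1ccc(OC)cc1 | intermediate
22 | O-boryl allylboration adduct (open hydroxy ester with O6–Bpin and O8–TES; C6, C7, C8 arranged as in 31) | COC(=O)C(=C)[C@@H]([C@H](OB1OC(C)(C)C(C)(C)O1)/C=C(\I)COCc1ccc(OC)cc1)[C@H](O[Si](CC)(CC)CC)C/C(CO[Si](C)(C)C(C)(C)C)=C\C=C | intermediate (not isolated)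
23 | C8-O-TES trans-lactone (triethylsilyl ether of 24) | C=C1C(=O)O[C@H](/C=C(\I)COCc2ccc(OC)cc2)[C@H]1[C@H](O[Si](CC)(CC)CC)C/C(CO[Si](C)(C)C(C)(C)C)=C\C=C | intermediate (not isolated)
24 | hydroxy trans-lactone: α-methylene-γ-butyrolactone with (Z)-CH=C(I)CH2OPMB on C6 and CH(OH)CH2C(CH2OTBS)=CH–CH=CH2 on C7 (C9 cis to C2); CIP 6S,7R,8R, the spatial arrangement of 6R,7R,8R in 31 (the iodine raises the rank of C5) | C=C1C(=O)O[C@H](/C=C(\I)COCc2ccc(OC)cc2)[C@H]1[C@H](O)C/C(CO[Si](C)(C)C(C)(C)C)=C\C=C | intermediate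
25 | (S)-2-methylbutanoic anhydride | CC[C@H](C)C(=O)OC(=O)[C@@H](C)CC | starting material
26 | (S)-2-methylbutanoate of 24 at O8 (CIP 6S,7R,8R) | C=C1C(=O)O[C@H](/C=C(\I)COCc2ccc(OC)cc2)[C@H]1[C@H](OC(=O)[C@@H](C)CC)C/C(CO[Si](C)(C)C(C)(C)C)=C\C=C | intermediate
27 | B-alkyl-9-BBN from 26 (boron on C3) | C=C1C(=O)O[C@H](/C=C(\I)COCc2ccc(OC)cc2)[C@H]1[C@H](OC(=O)[C@@H](C)CC)C/C(CO[Si](C)(C)C(C)(C)C)=C\CCB1C2CCCC1CCC2 | intermediate (not isolated)
28 | (6R,7R,8R)-14-[(tert-butyldimethylsilyl)oxy]-15-[(4-methoxybenzyl)oxy]-8-[(S)-2-methylbutanoyloxy]germacra-1(10),4,11(13)-trien-6,12-olide, both ring olefins ring-cis (CIP 1(10)E,4E) | C=C1C(=O)O[C@@H]2/C=C(/COCc3ccc(OC)cc3)CC/C=C(/CO[Si](C)(C)C(C)(C)C)C[C@@H](OC(=O)[C@@H](C)CC)[C@@H]12 | intermediate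
29 | 14-hydroxy-15-[(4-methoxybenzyl)oxy] analogue of 28 | C=C1C(=O)O[C@@H]2/C=C(/COCc3ccc(OC)cc3)CC/C=C(/CO)C[C@@H](OC(=O)[C@@H](C)CC)[C@@H]12 | intermediate
30 | 14-oxo-15-[(4-methoxybenzyl)oxy] analogue (PMB ether of 31) | C=C1C(=O)O[C@@H]2/C=C(/COCc3ccc(OC)cc3)CC/C=C(/C=O)C[C@@H](OC(=O)[C@@H](C)CC)[C@@H]12 | intermediate
31 | (6R,7R,8R)-15-hydroxy-8-[(S)-2-methylbutanoyloxy]-14-oxogermacra-1(10),4,11(13)-trien-6,12-olide, both ring olefins ring-cis (CNP0168859.6) | C=C1C(=O)O[C@@H]2/C=C(/CO)CC/C=C(/C=O)C[C@@H](OC(=O)[C@@H](C)CC)[C@@H]12 | target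

Total step count: 17. Longest linear sequence: 14 steps (steps 1–8 and 12–17); steps 9–11 make the iodoenal 21.

Steps most likely to fail

Step 14. Hydroboration may also take place at the exocyclic C11=C13 methylene, and the alkenylpalladium intermediate may be captured by that same olefin (Heck-type insertion) or by a second molecule (oligomerisation) before the ten-membered ring closes. The fallback sets out from 26. Conjugate addition of thiophenol (PhSH, cat. Et3N, CH2Cl2) should mask the methylene lactone as the β-phenylthio lactone F1 (C11 epimers). Hydroboration with 9-BBN should then give the B-alkyl-9-BBN F2, which is cyclised under the same palladium conditions to the macrocyclic sulfide F3. Oxidation (NaIO4, MeOH/H2O, 0 °C) to the sulfoxide F4 and thermal syn-elimination (toluene, 90 °C, CaCO3) should restore the exocyclic methylene and come back to the route at 28.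

Step 12. The C8 stereocentre may steer the aldehyde to the other face of C7 (addition anti to the silyloxy group instead of anti to the C8–C9 bond), so that facial selectivity is low or reversed. The fallback sets out from 3. The enantiomeric catalyst RuCl[(S,S)-TsDPEN](p-cymene) should give the (S)-hydroxy ester F5 and the (S)-lactone F6. The operations of steps 3 to 8 are repeated in this series through the aldol adduct F7, its mesylate F8, the (S,E)-dienyl lactone F9, the (S)-diol F10, the mono-TBS ether F11, the bis-silyl ether F12, the lithium acetylide F13, the (S)-ynoate F14, the alkenylalane F15 and the (S)-allylboronate F16. Allylboration of 21 under the conditions of step 12 should then pass through the O-boryl adduct F17 and the TES lactone F18 to the C8-epimeric hydroxy lactone F19, in which C6 and C7 are as in the target if the silyloxy-anti mode prevails. Mitsunobu esterification with (S)-2-methylbutanoic acid (PPh3, DIAD, toluene, 0 °C) inverts C8 and comes back to the route at 26.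

Step 8. The α-alumino enoate 15 may isomerise through its allenolate before C-alkylation, which would erode the olefin geometry and with it the anti (trans-lactone) outcome of step 12. The fallback sets out from 14. Palladium-catalysed syn-hydrostannation (Bu3SnH, Pd(PPh3)4, THF, 0 °C) should give the configurationally stable (E)-α-stannyl enoate F20. Iododestannylation (I2, CH2Cl2, 0 °C) should give the (E)-α-iodo enoate F21 with retention, and Negishi coupling with (pinacolatoboryl)methylzinc iodide (IZnCH2Bpin, Pd(PPh3)4, THF) comes back to the route at 16.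

Further compounds
F1 | step 14 | β-phenylthio lactone (thiophenol adduct of 26 at C13, C11 epimers) | c3ccccc3SCC1C(=O)O[C@H](/C=C(\I)COCc2ccc(OC)cc2)[C@H]1[C@H](OC(=O)[C@@H](C)CC)C/C(CO[Si](C)(C)C(C)(C)C)=C\C=C
F2 | step 14 | B-alkyl-9-BBN from F1 (boron on C3) | c3ccccc3SCC1C(=O)O[C@H](/C=C(\I)COCc2ccc(OC)cc2)[C@H]1[C@H](OC(=O)[C@@H](C)CC)C/C(CO[Si](C)(C)C(C)(C)C)=C\CCB1C2CCCC1CCC2
F3 | step 14 | macrocyclic sulfide (13-phenylthio-11,13-dihydro derivative of 28) | c4ccccc4SCC1C(=O)O[C@@H]2/C=C(/COCc3ccc(OC)cc3)CC/C=C(/CO[Si](C)(C)C(C)(C)C)C[C@@H](OC(=O)[C@@H](C)CC)[C@@H]12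
F4 | step 14 | sulfoxide of F3 | O=S(c4ccccc4)CC1C(=O)O[C@@H]2/C=C(/COCc3ccc(OC)cc3)CC/C=C(/CO[Si](C)(C)C(C)(C)C)C[C@@H](OC(=O)[C@@H](C)CC)[C@@H]12
F5 | step 12 | methyl (S)-4-hydroxy-6-(trimethylsilyl)hex-5-ynoate | COC(=O)CC[C@H](O)C#C[Si](C)(C)C
F6 | step 12 | (S)-5-[(trimethylsilyl)ethynyl]dihydrofuran-2(3H)-one | O=C1CC[C@H](O1)C#C[Si](C)(C)C
F7 | step 12 | (5S)-3-(1-hydroxyprop-2-en-1-yl)-5-[(trimethylsilyl)ethynyl]dihydrofuran-2(3H)-one, diastereomer mixture | O=C1C(C(O)C=C)C[C@H](O1)C#C[Si](C)(C)C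
F8 | step 12 | methanesulfonate of F7 | O=C1C(C(OS(C)(=O)=O)C=C)C[C@H](O1)C#C[Si](C)(C)C
F9 | step 12 | (3E,5S)-3-(prop-2-en-1-ylidene)-5-[(trimethylsilyl)ethynyl]dihydrofuran-2(3H)-one | O=C1/C(=C/C=C)C[C@H](O1)C#C[Si](C)(C)C
F10 | step 12 | (2E,4S)-2-(prop-2-en-1-ylidene)-6-(trimethylsilyl)hex-5-yne-1,4-diol | C=C/C=C(/CO)C[C@H](O)C#C[Si](C)(C)C
F11 | step 12 | (3E,6S)-4-{[(tert-butyldimethylsilyl)oxy]methyl}-8-(trimethylsilyl)octa-1,3-dien-7-yn-6-ol | C=C/C=C(/CO[Si](C)(C)C(C)(C)C)C[C@H](O)C#C[Si](C)(C)C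
F12 | step 12 | (3E,6S)-4-{[(tert-butyldimethylsilyl)oxy]methyl}-6-[(triethylsilyl)oxy]-8-(trimethylsilyl)octa-1,3-dien-7-yne | C=C/C=C(/CO[Si](C)(C)C(C)(C)C)C[C@H](O[Si](CC)(CC)CC)C#C[Si](C)(C)C
F13 | step 12 | lithium acetylide from F12 | C=C/C=C(/CO[Si](C)(C)C(C)(C)C)C[C@H](O[Si](CC)(CC)CC)C#C[Li]
F14 | step 12 | methyl (4S,6E)-6-{[(tert-butyldimethylsilyl)oxy]methyl}-4-[(triethylsilyl)oxy]nona-6,8-dien-2-ynoate | C=C/C=C(/CO[Si](C)(C)C(C)(C)C)C[C@H](O[Si](CC)(CC)CC)C#CC(=O)OC
F15 | step 12 | α-(diisobutylalumanyl) enoate from F14 | C=C/C=C(/CO[Si](C)(C)C(C)(C)C)C[C@H](O[Si](CC)(CC)CC)/C=C(/[Al](CC(C)C)CC(C)C)C(=O)OC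
F16 | step 12 | methyl (2Z,4S,6E)-6-{[(tert-butyldimethylsilyl)oxy]methyl}-2-[(4,4,5,5-tetramethyl-1,3,2-dioxaborolan-2-yl)methyl]-4-[(triethylsilyl)oxy]nona-2,6,8-trienoate | C=C/C=C(/CO[Si](C)(C)C(C)(C)C)C[C@H](O[Si](CC)(CC)CC)/C=C(/CB1OC(C)(C)C(C)(C)O1)C(=O)OC
F17 | step 12 | O-boryl allylboration adduct, C8 epimer of 22 | COC(=O)C(=C)[C@@H]([C@H](OB1OC(C)(C)C(C)(C)O1)/C=C(\I)COCc1ccc(OC)cc1)[C@@H](O[Si](CC)(CC)CC)C/C(CO[Si](C)(C)C(C)(C)C)=C\C=C
F18 | step 12 | C8-O-TES trans-lactone, C8 epimer of 23 | C=C1C(=O)O[C@H](/C=C(\I)COCc2ccc(OC)cc2)[C@H]1[C@@H](O[Si](CC)(CC)CC)C/C(CO[Si](C)(C)C(C)(C)C)=C\C=C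
F19 | step 12 | hydroxy trans-lactone, C8 epimer of 24 | C=C1C(=O)O[C@H](/C=C(\I)COCc2ccc(OC)cc2)[C@H]1[C@@H](O)C/C(CO[Si](C)(C)C(C)(C)C)=C\C=C
F20 | step 8 | methyl (2E,4R,6E)-6-{[(tert-butyldimethylsilyl)oxy]methyl}-2-(tributylstannyl)-4-[(triethylsilyl)oxy]nona-2,6,8-trienoate | C=C/C=C(/CO[Si](C)(C)C(C)(C)C)C[C@@H](O[Si](CC)(CC)CC)/C=C(/[Sn](CCCC)(CCCC)CCCC)C(=O)OC
F21 | step 8 | methyl (2E,4R,6E)-6-{[(tert-butyldimethylsilyl)oxy]methyl}-2-iodo-4-[(triethylsilyl)oxy]nona-2,6,8-trienoate | C=C/C=C(/CO[Si](C)(C)C(C)(C)C)C[C@@H](O[Si](CC)(CC)CC)/C=C(/I)C(=O)OC
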